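**Strategy**

Everything rests on cutting the C8–C9 bond of ring B in the hydroxymethyl-bearing drimane, where C9 sits between quaternary C10, the ether carbon C11 and the exocyclic C8=C12 methylene. A C9 radical, released from an epimeric thionocarbonate, cyclises 6-exo-dig onto a C8≡C12 alkyne: one operation closes ring B, sets C9 from either epimer and creates the methylene with the isocitrate ether already in place. The precursor is a ring-A cyclohexane cut out of dehydroabietic acid (C4, C5, C10 retained; the aromatic ring burnt to C8 and C9 carboxyls), joined to D-malate-derived isocitrate by Rh O–H insertion. The second drimane arises from the first by deoxygenation.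

Key step: step 13

Remark on numbering: drimane numbering is used for both terpene halves (ring A = C1–C5, C10; ring B = C5–C10; C11 on C9; C12 on C8; the C10 methyl defines the β face). Isocitrate carbons are C1' (CO2Me), C2' (O-bearing), C3', C4', C5' (CH2CO2) and C6' (carboxyl on C3').

Assumption: (R)-malic acid and dehydroabietic acid are bought as single enantiomers. Compounds 18 and 19 are carried as mixtures of C9 epimers, written with an undefined centre in their SMILES.

**Route**

Step 1
Reactants: 1 (R)-malic acid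
Product: 4 1-methyl hydrogen (R)-malate, via O-trifluoroacetylmalic anhydride 2 (not isolated), via O-trifluoroacetyl half ester 3 (not isolated)
Conditions: TFAA, 0 °C to rt; evaporate; MeOH, rt
Reagents that add atoms: methanol, CO
Why: Regioselective anhydride alcoholysis: methanol opens the O-acylated cyclic anhydride at the carbonyl next to the acyloxy group and then methanolyses the trifluoroacetate, with the stereocentre untouched.

Step 2
Reactants: 4 1-methyl hydrogen (R)-malate
Product: 5 4-allyl 1-methyl (R)-malate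
Conditions: allyl bromide, KHCO3, DMF, rt
Reagents that add atoms: allyl bromide, C=CCBr
Why: Carboxylate O-alkylation (SN2) should occur at the free acid only, since bicarbonate does not ionise the secondary hydroxyl.

Step 3
Reactants: 5 4-allyl 1-methyl (R)-malate
Product: 7 2-allyl 3-tert-butyl 1-methyl (1R,2S)-1-hydroxypropane-1,2,3-tricarboxylate (protected natural isocitrate), via dilithio alkoxide-enolate 6 (not isolated)
Conditions: LiHMDS (2.2 equiv), THF, −78 to −20 °C; BrCH2CO2tBu, −78 °C; AcOH quench at −78 °C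
Reagents that add atoms: tert-butyl bromoacetate, BrCC(=O)OC(C)(C)C
Why: Fráter–Seebach alkylation: the chelated alkoxide–enolate is alkylated anti to the C2' alkoxide, which sets C3' as (S) in the threo (natural isocitrate) series.

Step 4
Reactants: 8 dehydroabietic acid
Product: 9 dehydroabietinol (abieta-8,11,13-trien-18-ol)
Conditions: LiAlH4, THF, 0 °C to reflux
Reagents that add atoms: none
Why: Hydride reduction of the hindered C4 carboxylic acid to the primary alcohol changes no stereocentre.

Step 5
Reactants: 9 dehydroabietinol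
Product: 10 dehydroabietinol TIPS ether
Conditions: TIPSOTf, 2,6-lutidine, CH2Cl2, 0 °C
Reagents that add atoms: triisopropylsilyl triflate, CC(C)[Si](C(C)C)(C(C)C)OS(=O)(=O)C(F)(F)F
Why: Silylation with the silyl triflate should overcome the neopentyl hindrance and gives an ether chosen to survive the oxidation in step 6.

Step 6
Reactants: 10 dehydroabietinol TIPS ether
Product: 11 8,9-seco diacid (ring A with 4α-CH2OTIPS, 4β-CH3, 5α-H, 5β-CH2CH2CO2H, 10β-CH3, 10α-CO2H)
Conditions: RuCl3·xH2O (cat.), NaIO4 (excess), CCl4/MeCN/H2O, rt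
Reagents that add atoms: sodium periodate (oxygen delivered through RuO4), [Na+].[O-]I(=O)(=O)=O; water, O
Why: RuO4 oxidative degradation of the electron-rich trialkylbenzene ring (as in tetralin to adipic acid) should leave its two ipso carbons as the C8 and C9 carboxyls, with the sp3 centres C4, C5 and C10 untouched.

Step 7
Reactants: 11 8,9-seco diacid
Product: 12 mono methyl ester (C8 CO2Me, C9 CO2H free)
Conditions: EDC·HCl (1.05 equiv), DMAP (cat.), MeOH (5 equiv), CH2Cl2, 0 °C
Reagents that add atoms: methanol, CO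
Why: Steglich esterification should discriminate the unhindered CH2CH2CO2H from the tertiary C9 acid on quaternary C10.

Step 8
Reactants: 12 mono methyl ester
Product: 14 alkynyl acid (C8≡C12H terminal alkyne, C9 CO2H), via aldehyde acid 13 (not isolated)
Conditions: DIBAL-H (2.2 equiv), CH2Cl2, −78 °C; then MeOH, K2CO3, Ohira–Bestmann reagent, 0 °C to rt
Reagents that add atoms: dimethyl (1-diazo-2-oxopropyl)phosphonate, CC(=O)C(=[N+]=[N-])P(=O)(OC)OC
Why: DIBAL half-reduction of the ester (the hindered aluminium carboxylate is inert at −78 °C) followed in the same flask by Seyferth–Gilbert homologation with the Ohira–Bestmann reagent should give the terminal alkyne.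

Step 9
Reactants: 14 alkynyl acid
Product: 16 diazoketone (C10–C9(=O)–C11H=N2), via acid chloride 15 (not isolated)
Conditions: 1-chloro-N,N,2-trimethylprop-1-en-1-amine (Ghosez reagent), CH2Cl2, 0 °C to rt; then CH2N2 (3 equiv), Et2O, 0 °C
Reagents that add atoms: diazomethane, C=[N+]=[N-]
Why: Neutral acid chloride formation and acylation of diazomethane (first stage of the Arndt–Eistert sequence) add C11 without touching the silyl ether or the alkyne.

Step 10
Reactants: 16 diazoketone; 7 protected isocitrate (3 equiv, excess recovered)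
Product: 17 α-alkoxy ketone (C9 ketone, C11H2–O–C2' ether to the isocitrate triester)
Conditions: Rh2(OAc)4 (2 mol %), CH2Cl2, rt, slow addition of 16
Reagents that add atoms: none
Why: Rh(II)-carbenoid O–H insertion forms the C11–O bond without breaking any bond at C2' or C3', so the isocitrate configuration is carried over unchanged, and excess alcohol with slow addition favours O–H over intramolecular C–H insertion.

Step 11
Reactants: 17 α-alkoxy ketone
Product: 18 C9 carbinol (both C9 epimers)
Conditions: NaBH4, CeCl3·7H2O, MeOH/THF, −40 °C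
Reagents that add atoms: none
Why: Luche-type borohydride reduction should reduce the ketone in the presence of the three esters, and the epimer mixture is acceptable because step 13 erases the C9 configuration.

Step 12
Reactants: 18 C9 carbinol
Product: 19 C9 O-phenyl thionocarbonate (both C9 epimers)
Conditions: PhOC(S)Cl, pyridine, DMAP, MeCN, rt to 40 °C
Reagents that add atoms: O-phenyl chlorothionoformate, S=C(Cl)Oc1ccccc1
Why: DMAP-assisted O-thioacylation of the hindered secondary alcohol gives the Barton–McCombie radical precursor.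

Step 13
Reactants: 19 C9 O-phenyl thionocarbonate
Product: 20 ring-closed 4α-(TIPS-oxymethyl)albicanyl isocitrate ether (9S, exocyclic C8=C12)
Conditions: Bu3SnH (1.5 equiv) and AIBN (0.2 equiv) by syringe pump, PhH (0.005 M), 80 °C
Reagents that add atoms: none
Why: Bu3Sn• adds to the C=S group and β-scission of the C9–O bond releases the secondary C9 radical, the same planar species from either epimer, which attacks the proximal alkyne carbon C8; the C12 vinyl radical then takes hydrogen from Bu3SnH and the chain continues. The closest known reaction type is the Barton–McCombie-initiated tin hydride cyclisation of an alkyl radical onto a terminal alkyne. Ring B (C5–C6–C7–C8–C9–C10) closes in the 6-exo-dig mode, and the exocyclic C8=C12 methylene appears in the same event. C9 is set in a chair-like transition state anchored by the equatorial C5–C6 and C10–C9 bonds of ring A with the C10 methyl axial; the CH2O(isocitrate) arm is expected to take the pseudo-equatorial site, giving the 9β-CH2OR, 9α-H centre of a trans-decalin. The step needs cyclisation to outrun direct reduction and 1,5-hydrogen transfer, which the quaternary C10, the ring-A preorganisation and slow hydride addition at high dilution should secure; exo attack at C8 over endo attack at C12 is secured by ring size.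

Step 14
Reactants: 20 ring-closed TIPS ether
Product: 21 4α-(hydroxymethyl)albicanyl isocitrate ether (free C4 CH2OH)
Conditions: HF·pyridine, THF/pyridine, 0 °C to rt
Reagents that add atoms: none
Why: Buffered fluoride desilylation should spare the methyl, allyl and tert-butyl esters and the exocyclic alkene.

Step 15
Reactants: 21 4α-(hydroxymethyl)albicanyl isocitrate ether
Product: 22 O-(imidazol-1-ylthiocarbonyl) derivative of 21
Conditions: 1,1'-thiocarbonyldiimidazole, DMAP (cat.), toluene, 70 °C
Reagents that add atoms: 1,1'-thiocarbonyldiimidazole, S=C(n1ccnc1)n1ccnc1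
Why: Thioacylation of the primary neopentyl alcohol prepares it for Barton–McCombie deoxygenation.

Step 16
Reactants: 22 thiocarbonylimidazolide
Product: 23 albicanyl isocitrate triester (C4 gem-dimethyl; Me, allyl, tBu esters)
Conditions: Bu3SnH, AIBN, toluene, 110 °C
Reagents that add atoms: none
Why: Barton–McCombie deoxygenation turns the C4 CH2O group into the second C4 methyl, giving the albicanyl half with its three stereocentres unchanged.

Step 17
Reactants: 23 albicanyl isocitrate triester
Product: 24 albicanyl isocitrate C6' acid (C1' methyl ester, C5' tert-butyl ester)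
Conditions: Pd(PPh3)4 (5 mol %), morpholine, THF, rt
Reagents that add atoms: none
Why: Tsuji–Trost deallylation frees only the C6' carboxyl, because methyl and tert-butyl esters and the 1,1-disubstituted alkene do not ionise on Pd(0).

Step 18
Reactants: 24 albicanyl isocitrate C6' acid; 21 4α-(hydroxymethyl)albicanyl isocitrate ether
Product: 25 fully protected dimer (C6' ester to the C4 CH2O of the second drimane; one allyl and two tert-butyl esters)
Conditions: EDC·HCl, DMAP (0.3 equiv), CH2Cl2, 0 °C to rt
Reagents that add atoms: none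
Why: Steglich esterification of the equatorial primary neopentyl alcohol, run without added trialkylamine to limit epimerisation at C3' and β-elimination of the C2' alkoxy group.

Step 19
Reactants: 25 fully protected dimer
Product: 26 dimer mono-acid (C6' acid of the hydroxymethyl-derived half free; two tert-butyl esters)
Conditions: Pd(PPh3)4 (5 mol %), morpholine, THF, rt
Reagents that add atoms: none
Why: Tsuji–Trost deallylation removes the single allyl ester under neutral conditions.

Step 20
Reactants: 26 dimer mono-acid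
Product: 28 CNP0420141.2 (target), via tris(trimethylsilyl) ester 27 (not isolated)
Conditions: TMSOTf, 2,6-lutidine, CH2Cl2, 0 °C; then pH 4 aqueous buffer
Reagents that add atoms: none
Why: Silyl triflate-mediated cleavage of the tert-butyl esters to silyl esters (loss of isobutene) is non-protic and lutidine-buffered, which should spare both exocyclic alkenes, the methyl esters and the inter-unit ester before mild hydrolysis.

**Compound list**

1 | (R)-malic acid | O[C@@H](C(=O)O)CC(=O)O | starting material
2 | (R)-2-(trifluoroacetoxy)succinic anhydride | O=C1C[C@@H](OC(=O)C(F)(F)F)C(=O)O1 | intermediate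
3 | (R)-4-methoxy-4-oxo-3-(trifluoroacetoxy)butanoic acid | OC(=O)C[C@@H](OC(=O)C(F)(F)F)C(=O)OC | intermediate
4 | 1-methyl hydrogen (R)-malate | O[C@@H](C(=O)OC)CC(=O)O | intermediate
5 | 4-allyl 1-methyl (R)-malate | O[C@@H](C(=O)OC)CC(=O)OCC=C | intermediate
6 | dilithio alkoxide–enolate of 5 | [Li]O[C@@H](C(=O)OC)C=C(O[Li])OCC=C | intermediate
7 | 2-allyl 3-tert-butyl 1-methyl (1R,2S)-1-hydroxypropane-1,2,3-tricarboxylate | O[C@@H](C(=O)OC)[C@H](CC(=O)OC(C)(C)C)C(=O)OCC=C | intermediate
8 | dehydroabietic acid (4R,5R,10S) | OC(=O)[C@]1(C)CCC[C@]2(C)c3ccc(C(C)C)cc3CC[C@@H]12 | starting material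
9 | dehydroabietinol | OC[C@]1(C)CCC[C@]2(C)c3ccc(C(C)C)cc3CC[C@@H]12 | intermediate
10 | dehydroabietinol TIPS ether | CC(C)[Si](C(C)C)(C(C)C)OC[C@]1(C)CCC[C@]2(C)c3ccc(C(C)C)cc3CC[C@@H]12 | intermediate
11 | 8,9-seco diacid (C9 CO2H on C10, CH2CH2CO2H on C5) | CC(C)[Si](C(C)C)(C(C)C)OC[C@]1(C)CCC[C@](C)(C(=O)O)[C@H]1CCC(=O)O | intermediate
12 | seco acid, C8 methyl ester | CC(C)[Si](C(C)C)(C(C)C)OC[C@]1(C)CCC[C@](C)(C(=O)O)[C@H]1CCC(=O)OC | intermediate
13 | seco acid, C8 aldehyde | CC(C)[Si](C(C)C)(C(C)C)OC[C@]1(C)CCC[C@](C)(C(=O)O)[C@H]1CCC=O | intermediate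
14 | seco alkynyl acid (C8≡C12) | CC(C)[Si](C(C)C)(C(C)C)OC[C@]1(C)CCC[C@](C)(C(=O)O)[C@H]1CCC#C | intermediate
15 | seco alkynyl acid chloride | CC(C)[Si](C(C)C)(C(C)C)OC[C@]1(C)CCC[C@](C)(C(=O)Cl)[C@H]1CCC#C | intermediate
16 | seco alkynyl diazoketone | CC(C)[Si](C(C)C)(C(C)C)OC[C@]1(C)CCC[C@](C)(C(=O)C=[N+]=[N-])[C@H]1CCC#C | intermediate
17 | C9 ketone, C11–O–C2' isocitrate ether | CC(C)[Si](C(C)C)(C(C)C)OC[C@]1(C)CCC[C@](C)(C(=O)CO[C@@H](C(=O)OC)[C@H](CC(=O)OC(C)(C)C)C(=O)OCC=C)[C@H]1CCC#C | intermediate
18 | C9 carbinol (C9 epimer mixture) | CC(C)[Si](C(C)C)(C(C)C)OC[C@]1(C)CCC[C@](C)(C(O)CO[C@@H](C(=O)OC)[C@H](CC(=O)OC(C)(C)C)C(=O)OCC=C)[C@H]1CCC#C | intermediate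
19 | C9 O-phenyl thionocarbonate (C9 epimer mixture) | CC(C)[Si](C(C)C)(C(C)C)OC[C@]1(C)CCC[C@](C)(C(OC(=S)Oc2ccccc2)CO[C@@H](C(=O)OC)[C@H](CC(=O)OC(C)(C)C)C(=O)OCC=C)[C@H]1CCC#C | intermediate
20 | 4α-(TIPS-oxymethyl)albicanyl isocitrate ether (Me, allyl, tBu esters) | CC(C)[Si](C(C)C)(C(C)C)OC[C@]1(C)CCC[C@]2(C)[C@@H](CO[C@@H](C(=O)OC)[C@H](CC(=O)OC(C)(C)C)C(=O)OCC=C)C(=C)CC[C@@H]12 | intermediate
21 | 4α-(hydroxymethyl)albicanyl isocitrate ether (Me, allyl, tBu esters) | OC[C@]1(C)CCC[C@]2(C)[C@@H](CO[C@@H](C(=O)OC)[C@H](CC(=O)OC(C)(C)C)C(=O)OCC=C)C(=C)CC[C@@H]12 | intermediate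
22 | thiocarbonylimidazolide of 21 | S=C(OC[C@]1(C)CCC[C@]2(C)[C@@H](CO[C@@H](C(=O)OC)[C@H](CC(=O)OC(C)(C)C)C(=O)OCC=C)C(=C)CC[C@@H]12)n1ccnc1 | intermediate
23 | albicanyl isocitrate ether (Me, allyl, tBu esters) | CC1(C)CCC[C@]2(C)[C@@H](CO[C@@H](C(=O)OC)[C@H](CC(=O)OC(C)(C)C)C(=O)OCC=C)C(=C)CC[C@@H]12 | intermediate
24 | albicanyl isocitrate ether, C6' acid (Me, tBu esters) | CC1(C)CCC[C@]2(C)[C@@H](CO[C@@H](C(=O)OC)[C@H](CC(=O)OC(C)(C)C)C(=O)O)C(=C)CC[C@@H]12 | intermediate
25 | protected dimer (allyl and two tBu esters) | C=C1CC[C@H]2C(C)(C)CCC[C@]2(C)[C@H]1CO[C@@H](C(=O)OC)[C@H](CC(=O)OC(C)(C)C)C(=O)OC[C@]1(C)CCC[C@]2(C)[C@@H](CO[C@@H](C(=O)OC)[C@H](CC(=O)OC(C)(C)C)C(=O)OCC=C)C(=C)CC[C@@H]12 | intermediate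
26 | dimer mono-acid (two tBu esters) | C=C1CC[C@H]2C(C)(C)CCC[C@]2(C)[C@H]1CO[C@@H](C(=O)OC)[C@H](CC(=O)OC(C)(C)C)C(=O)OC[C@]1(C)CCC[C@]2(C)[C@@H](CO[C@@H](C(=O)OC)[C@H](CC(=O)OC(C)(C)C)C(=O)O)C(=C)CC[C@@H]12 | intermediate
27 | dimer tris(trimethylsilyl) ester | C=C1CC[C@H]2C(C)(C)CCC[C@]2(C)[C@H]1CO[C@@H](C(=O)OC)[C@H](CC(=O)O[Si](C)(C)C)C(=O)OC[C@]1(C)CCC[C@]2(C)[C@@H](CO[C@@H](C(=O)OC)[C@H](CC(=O)O[Si](C)(C)C)C(=O)O[Si](C)(C)C)C(=C)CC[C@@H]12 | intermediate
28 | CNP0420141.2 | C=C1CC[C@H]2C(C)(C)CCC[C@]2(C)[C@H]1CO[C@@H](C(=O)OC)[C@H](CC(=O)O)C(=O)OC[C@]1(C)CCC[C@]2(C)[C@@H](CO[C@@H](C(=O)OC)[C@H](CC(=O)O)C(=O)O)C(=C)CC[C@@H]12 | target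

**Step count and risks**

Total steps: 20. Longest linear sequence: 17 steps (steps 4–20 from dehydroabietic acid 8); the isocitrate branch (steps 1–3) joins at step 10.

Steps most likely to fail:

Step 13 (key step). The C9 radical may be reduced before it cyclises, may take a hydrogen from C7 by 1,5-transfer, or may close with poor facial selectivity at C9. Fallback with reversed radical polarity, setting out from carbinol 18: Burgess dehydration towards C11 (the only β-hydrogens) should give the (E)-enol ether F1. Bu3SnH/AIBN then adds the stannyl radical to the terminal alkyne carbon C12 (Stork vinyl-radical cyclisation), and the C8 vinyl radical closes the same C8–C9 bond 6-exo-trig onto the enol ether to give the vinylstannane F2. Protodestannylation with acetic acid comes back to the route at 20.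

Step 10. The carbenoid may insert into ring C–H bonds or react with the alkyne faster than with the hindered, electron-poor hydroxyl of 7. Fallback without a carbenoid, setting out from alkynyl acid 14: LiAlH4 reduction to the neopentyl alcohol F3, Dess–Martin oxidation to the non-enolisable aldehyde F4, and Corey–Chaykovsky methylenation (Me3S+ I−, KHMDS) to the terminal epoxide F5 as an epimer mixture. Lewis-acid-catalysed opening ((salen)Co(III) or BF3·OEt2) of F5 at its terminal carbon by alcohol 7 comes back to the route at carbinol 18.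

Step 16. Fragmentation of the primary thiocarbonyl adduct to a neopentyl primary radical may be slow, so that the alcohol is regenerated or the thiocarbonyl group is only partly reduced. Ionic fallback setting out from alcohol 21: Dess–Martin oxidation to the aldehyde F6, condensation with TsNHNH2 to the tosylhydrazone F7, and catecholborane followed by NaOAc·3H2O (Kabalka reduction, loss of sulfinate and N2) come back to the route at 23.

**Further compounds**

F1 | step 13 | (E)-enol ether from dehydration of 18 (C9=C11–O–C2') | CC(C)[Si](C(C)C)(C(C)C)OC[C@]1(C)CCC[C@](C)(/C=C/O[C@@H](C(=O)OC)[C@H](CC(=O)OC(C)(C)C)C(=O)OCC=C)[C@H]1CCC#C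
F2 | step 13 | ring-closed C12 tributylstannyl alkene | CC(C)[Si](C(C)C)(C(C)C)OC[C@]1(C)CCC[C@]2(C)[C@@H](CO[C@@H](C(=O)OC)[C@H](CC(=O)OC(C)(C)C)C(=O)OCC=C)C(=C[Sn](CCCC)(CCCC)CCCC)CC[C@@H]12
F3 | step 10 | seco alkynyl C9 primary alcohol | CC(C)[Si](C(C)C)(C(C)C)OC[C@]1(C)CCC[C@](C)(CO)[C@H]1CCC#C
F4 | step 10 | seco alkynyl C9 aldehyde | CC(C)[Si](C(C)C)(C(C)C)OC[C@]1(C)CCC[C@](C)(C=O)[C@H]1CCC#C
F5 | step 10 | seco alkynyl C9–C11 epoxide (epimer mixture) | CC(C)[Si](C(C)C)(C(C)C)OC[C@]1(C)CCC[C@](C)(C2CO2)[C@H]1CCC#C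
F6 | step 16 | C4 aldehyde from 21 | O=C[C@]1(C)CCC[C@]2(C)[C@@H](CO[C@@H](C(=O)OC)[C@H](CC(=O)OC(C)(C)C)C(=O)OCC=C)C(=C)CC[C@@H]12
F7 | step 16 | C4 aldehyde tosylhydrazone | Cc1ccc(cc1)S(=O)(=O)NN=C[C@]1(C)CCC[C@]2(C)[C@@H](CO[C@@H](C(=O)OC)[C@H](CC(=O)OC(C)(C)C)C(=O)OCC=C)C(=C)CC[C@@H]12
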